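# Proposed synthesis of CNP0316116.1 (17) by a copper-catalysed borylative allene–aldehyde ring closure

Compounds are numbered 1–17 in the order in which they appear in the steps; 17 is the target. Benzofuran numbering is used for the ring atoms, Ca is the vinyl carbon on C2, and C1' is the carbinol carbon of the C5 side chain.

## The problem

Target 17 is a 2,3-dihydrobenzofuran. Its five-membered ring (O1, C2, C3, C3a, C7a) carries a 1-formylethenyl group on C2 (Ca bearing =CH2 and CHO) cis to an isovalerate on C3, and C5 of the benzene ring carries a (1R)-1-(isovaleryloxy)ethyl chain. C2 and C3 (2R,3R) are neighbours and can be made in one event or control each other. C1' lies across the arene, cannot be relayed from the ring and needs reagent control.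

The functional groups leave little room. The C3 ester is benzylic and anti to C2–H, so acid or base can expel isovaleric acid and aromatise the ring to a benzofuran. The C1' ester sits on a benzylic carbon para to O1 and ionises easily. The 2-substituted acrolein is a Michael acceptor and, beside a free cis C3–OH, would close to a lactol. The aldehyde must therefore appear last, under neutral conditions, after both alcohols are acylated.

The feature that opens the structure is the pattern around C2–C3. C2 bears O1, one hydrogen and Ca. C3 bears an oxygen and the aromatic carbon C3a, which is ortho to the O1-bearing C7a. Read backwards, O1–C2–Ca=CH2 is the oxygen-bearing terminus of an allyl metal derived from an aryloxyallene, and C3 is an ortho formyl carbon. Joining them closes the dihydrofuran ring, and a boron placed on the central allene carbon ends on Ca as the handle for the missing formyl carbon.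

## Retrosynthesis

**17 ⇒ 16.** No skeletal bond is cut; the formyl group is taken back to the primary allylic alcohol 16. This leaves only one neutral operation in the presence of the enal and avoids two steps of aldehyde protection. The forward step must oxidise an allylic alcohol without acid or base, because of the benzylic esters and the elimination to the benzofuran.

**16 ⇒ 14 (through 15).** The Ca–CH2 bond is cut. The carbon is delivered to a boron-bearing Ca by a 1,2-metallate shift (giving 15) and the C–B bond is then exchanged for C–O. The neighbouring options are less attractive: allylic oxidation of a methyl group on Ca is undirected and acidic, and carbonylation of a vinyl halide brings zerovalent palladium next to an allylic aryl ether. Precursor 14 is one carbon shorter and carries a robust alkenyl boronate. The carbenoid must choose boron over two ester carbonyls.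

**14 ⇒ 12 + 13.** Both acyl–oxygen bonds are cut together, since the two alcohols receive the same acyl group from 13 and need no differentiation. The acylation is placed before the formyl carbon exists, because a free cis C3–OH next to the aldehyde would be trapped as a lactol. The forward step must not ionise either benzylic position.

**12 ⇒ 11.** The C1'–H bond is cut (hydride addition to the acetyl group). C1' cannot be relayed from C2/C3, and an aryl methyl ketone is the best substrate class for catalytic asymmetric transfer hydrogenation. Keeping the side chain as acetyl up to this point costs no protecting group in the key step. The reduction must tolerate the alkenyl boronate and the benzylic C3 alcohol.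

**11 ⇒ 8 + 9 (key disconnection).** The C2–C3 bond and the Ca–B bond are cut, which opens the dihydrofuran ring. Cutting O1–C2 or C3–O instead would leave one stereocentre to be made separately and the other to be relayed. Cutting C2–C3 creates both from the flat, achiral allenyl ether 8 and the diboron reagent 9, and puts boron on Ca. The forward reaction must place boron on the central allene carbon, close cis, select one face, and take the aldehyde in preference to the ketone.

**8 ⇒ 7 ⇒ 6.** No skeletal bond is cut; the two carbonyls are taken back to the diol 7 and its bis-silyl ether 6. The allene cannot be generated by base in the presence of an aryl aldehyde and an enolisable methyl ketone. Acetals would need acid for removal, which an enol-ether-type allene may not survive, whereas silyl ethers leave with fluoride and the benzylic alcohols are re-oxidised under neutral conditions.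

**6 ⇒ 5.** Only hydrogens move: the aryloxyallene 6 comes from the propargyl ether 5 by base-mediated isomerisation. The forward step must stop at the allene and not go on to the 1-propynyl ether.

**5 ⇒ 4 ⇒ 3 ⇒ 1 + 2.** The silyl groups are removed and the alcohols returned to the carbonyls of 3 (reduction in the forward sense). The O–CH2 bond is then cut to the commercial phenol 1 and propargyl bromide 2.

## Roads not taken

**Alternative 1: the benzene ring assembled last by rhodium-catalysed (2+2+2) cyclotrimerisation.**
- Cut: the bonds C3a–C7a, C4–C5 and C6–C7.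
- Forward step: [Rh(cod)2]BF4/BINAP joins the ynol ether–propargylic ester diyne A2 with the chiral-pool alkyne ester A3 to give the isopropenyl compound A1. Allylic oxidation of the methyl group would then lead to 17.
- Merits: it is the most convergent plan, C1' comes from the chiral pool, and both isovalerates are in place before the key step.
- Weak points:
  - A2 already contains C2 and C3 as an acyclic pair, so the ring stereochemistry is moved into a precursor that needs its own asymmetric synthesis.
  - Terminal ynol ethers are made by strong-base eliminations and are hydrolytically fragile, which fits badly with the neighbouring ester.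
  - The propargylic ester can ionise or migrate under cationic monovalent rhodium.
  - The orientation of A3 (C5 versus C6 substitution) rests on a small electronic difference between the two alkyne ends of A2.
  - The final SeO2-type oxidation is undirected and acidic, in a molecule with two acid-labile benzylic esters.
- Comparison: Alternative 1 is better in convergence and in needing no late acylation. The chosen plan answers with a trivial achiral precursor (8), both ring stereocentres from one event, and a directed introduction of the formyl carbon through boron.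

**Alternative 2: late benzylic C–H lactonisation to install the C3 oxygen.**
- Cut: the C3–O bond.
- Forward step: the C2 acetic acid A5 captures the benzylic C3–H oxidatively (PhI(OAc)2/KBr, or CuOAc with N-fluorobenzenesulfonimide) to give the cis-fused lactone A4.
- Merits: only C2 has to be made, and it dictates C3 with certainty because the bicyclic lactone can only be cis-fused. That relay is more reliable than any catalyst control.
- Weak points:
  - The C3–H is benzylic on an acetyl-deactivated arene and competes with the C2–H (alpha to oxygen) and the acetyl methyl group.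
  - Dihydrobenzofurans under oxidative conditions tend to aromatise.
  - The lactone carbon is not yet the formyl carbon: methylenation and partial reduction are needed, and reduction to the aldehyde level leaves the C3 oxygen and the new carbonyl tied as a cyclic hemiacetal. Acylating C3–OH while freeing the aldehyde is then the unsolved end problem.
- Comparison: Alternative 2 is better in relative stereocontrol and in the simplicity of its precursor. The chosen plan depends on a chiral catalyst for the absolute sense, but it keeps Ca as a boronate until both esters are in place and so never meets the lactol.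

**Alternative 3: palladium-mediated carbonylative double cyclisation of an allenyl carbinol.**
- Cut: O1–C2, the Ca–carbonyl bond and the lactone C–O bond.
- Forward step: PdCl2/CuCl2 under CO makes the phenol of A7 add to the proximal allene carbon, the vinylpalladium inserts CO, and the C3 hydroxyl closes the α-methylene lactone A6.
- Merits: one operation forms both rings and places the future formyl carbon on Ca from carbon monoxide. No separate homologation is needed, which the chosen plan cannot match.
- Weak points:
  - Under divalent palladium, α-allenyl carbinols usually cyclise through their own hydroxyl onto the distal allene carbon (2,5-dihydrofuran formation), in competition with phenol attack.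
  - C2 is fixed in the oxypalladation before the lactone closes, so a trans adduct cannot lactonise and is diverted.
  - Stoichiometric CuCl2 meets a free, electron-rich phenol.
  - A6 leads to the same cyclic-hemiacetal endgame as Alternative 2, with an added risk of conjugate reduction of the methylene lactone.
- Comparison: Alternative 3 is more step-economical in carbon. The chosen plan spends two operations on the formyl carbon (homologation–oxidation, then alcohol oxidation) and gains oxygen functions that stay differentiated until the end.

Key step: step 7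

## Route

Assumption: the antipode of Ph-BPE (1,2-bis(2,5-diphenylphospholan-1-yl)ethane) that delivers the (2R,3R) series cannot be assigned in advance for this substrate class. The route is written with (S,S)-Ph-BPE, and the mirror-image ligand takes its place if the first run shows the opposite sense. Compounds 4–7 are racemic at the carbinol carbon, which is erased in step 6.

Step 1
Reactants: 1 5-acetyl-2-hydroxybenzaldehyde; 2 3-bromoprop-1-yne
Product: 3 5-acetyl-2-(prop-2-yn-1-yloxy)benzaldehyde
Conditions: K2CO3, DMF, rt
Reagents that add atoms: 3-bromoprop-1-yne (2), C#CCBr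
Why: Williamson etherification of a phenol made acidic by its para acetyl and ortho formyl groups with a primary propargylic bromide; carbonate base leaves both carbonyls untouched.

Step 2
Reactants: 3 5-acetyl-2-(prop-2-yn-1-yloxy)benzaldehyde
Product: 4 (1RS)-1-[3-(hydroxymethyl)-4-(prop-2-yn-1-yloxy)phenyl]ethan-1-ol
Conditions: NaBH4, MeOH, 0 °C
Reagents that add atoms: none
Why: Borohydride reduction of the aryl aldehyde and aryl ketone removes both base-sensitive carbonyls before the isomerisation; the carbinol centre formed here is racemic and is erased again in step 6.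

Step 3
Reactants: 4 (1RS)-1-[3-(hydroxymethyl)-4-(prop-2-yn-1-yloxy)phenyl]ethan-1-ol
Product: 5 (1RS)-1-[3-({[tert-butyl(dimethyl)silyl]oxy}methyl)-4-(prop-2-yn-1-yloxy)phenyl]ethyl tert-butyl(dimethyl)silyl ether
Conditions: TBSCl, imidazole, DMF, rt
Reagents that add atoms: tert-butyl(chloro)dimethylsilane, CC(C)(C)[Si](C)(C)Cl
Why: Standard imidazole-promoted silylation of a primary and a secondary benzylic alcohol; the silyl ethers are inert to KOt-Bu and can later be removed with fluoride without acid.

Step 4
Reactants: 5 (1RS)-1-[3-({[tert-butyl(dimethyl)silyl]oxy}methyl)-4-(prop-2-yn-1-yloxy)phenyl]ethyl tert-butyl(dimethyl)silyl ether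
Product: 6 (1RS)-1-[3-({[tert-butyl(dimethyl)silyl]oxy}methyl)-4-(propa-1,2-dien-1-yloxy)phenyl]ethyl tert-butyl(dimethyl)silyl ether
Conditions: KOt-Bu (0.5 equiv), THF, 0 °C → rt
Reagents that add atoms: none
Why: Base-mediated propargyl-to-allene isomerisation of an aryl propargyl ether, which stops at the aryloxyallene in THF at or below room temperature; the substrate has no other acidic C–H and no carbonyl group.

Step 5
Reactants: 6 (1RS)-1-[3-({[tert-butyl(dimethyl)silyl]oxy}methyl)-4-(propa-1,2-dien-1-yloxy)phenyl]ethyl tert-butyl(dimethyl)silyl ether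
Product: 7 (1RS)-1-[3-(hydroxymethyl)-4-(propa-1,2-dien-1-yloxy)phenyl]ethan-1-ol
Conditions: TBAF, AcOH (1:1), THF, 0 °C → rt
Reagents that add atoms: none
Why: Fluoride desilylation of both benzylic silyl ethers; buffering with acetic acid keeps the ortho benzylic alkoxide from adding to the allenyl ether, and the medium is too weakly acidic to hydrolyse it.

Step 6
Reactants: 7 (1RS)-1-[3-(hydroxymethyl)-4-(propa-1,2-dien-1-yloxy)phenyl]ethan-1-ol
Product: 8 5-acetyl-2-(propa-1,2-dien-1-yloxy)benzaldehyde
Conditions: MnO2 (excess), CH2Cl2, rt → 40 °C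
Reagents that add atoms: none
Why: Heterogeneous MnO2 oxidation of benzylic alcohols takes the primary one to the aldehyde and the secondary one to the aryl ketone under neutral conditions that leave the allenyl ether alone.

Step 7
Reactants: 8 5-acetyl-2-(propa-1,2-dien-1-yloxy)benzaldehyde; 9 bis(pinacolato)diboron
Product: 11 1-{(2R,3R)-3-hydroxy-2-[1-(4,4,5,5-tetramethyl-1,3,2-dioxaborolan-2-yl)ethenyl]-2,3-dihydro-1-benzofuran-5-yl}ethan-1-one, via 3-O-pinacolboryl ether 10 (not isolated)
Conditions: CuCl (5 mol%), (S,S)-Ph-BPE (6 mol%), NaOt-Bu (15 mol%), THF, 0 °C → rt; aq. NH4Cl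
Reagents that add atoms: bis(pinacolato)diboron (9), CC1(C)OB(OC1(C)C)B1OC(C)(C)C(C)(C)O1
Why: Proposed new method: the closest known reaction type is the copper-catalysed enantioselective borylative coupling of allenes with aldehydes and ketones using B2pin2 and a chiral phosphine, applied here intramolecularly to an aryloxyallene, which has not been shown. The ligand-bound Cu–Bpin species formed from CuCl, NaOt-Bu and 9 adds across the terminal C=C of the allene with boron on the central carbon, giving a 2-boryl-3-aryloxyallylcopper with copper on the CH2 terminus. Its oxygen-bearing γ-carbon attacks the ortho formyl group through a closed chair-like six-membered transition state (Cu, CH2, Ca, C2, C3, O), forming C2–C3 and closing the dihydrofuran ring in a 5-exo-trig mode at the formyl carbon. Because Ca and the carbonyl oxygen both belong to that cyclic transition state they are gauche about the new bond, and with the arene bridging O1 and C3 this can only give the 2,3-cis ring, so the relative configuration is fixed by the tether. The absolute configuration (2R,3R) is set by the chiral bisphosphine on copper, which selects the face of the aldehyde. The copper alkoxide is turned over by 9 to the boryl ether 10, which is hydrolysed on work-up. The step needs boron on the central allene carbon (the normal sense of borylcupration of allenes), the aldehyde ahead of the aryl ketone (intramolecular five-membered closure at the more electrophilic carbonyl) and allene insertion ahead of direct borylation of the aldehyde (allenes being the faster partners of Cu–B species).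

Step 8
Reactants: 11 1-{(2R,3R)-3-hydroxy-2-[1-(4,4,5,5-tetramethyl-1,3,2-dioxaborolan-2-yl)ethenyl]-2,3-dihydro-1-benzofuran-5-yl}ethan-1-one
Product: 12 (2R,3R)-5-[(1R)-1-hydroxyethyl]-2-[1-(4,4,5,5-tetramethyl-1,3,2-dioxaborolan-2-yl)ethenyl]-2,3-dihydro-1-benzofuran-3-ol
Conditions: RuCl[(R,R)-TsDPEN](p-cymene) (2 mol%), HCO2H/Et3N (5:2), CH2Cl2, rt
Reagents that add atoms: none
Why: Noyori asymmetric transfer hydrogenation of an aryl methyl ketone; the (R,R)-TsDPEN ruthenium hydride gives the (R)-1-arylethanol by catalyst control, independent of the distant ring stereocentres, and formate makes the reduction irreversible. The alkenyl boronate and the secondary alcohol are not substrates for this catalyst.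

Step 9
Reactants: 12 (2R,3R)-5-[(1R)-1-hydroxyethyl]-2-[1-(4,4,5,5-tetramethyl-1,3,2-dioxaborolan-2-yl)ethenyl]-2,3-dihydro-1-benzofuran-3-ol; 13 3-methylbutanoyl chloride
Product: 14 (1R)-1-{(2R,3R)-3-[(3-methylbutanoyl)oxy]-2-[1-(4,4,5,5-tetramethyl-1,3,2-dioxaborolan-2-yl)ethenyl]-2,3-dihydro-1-benzofuran-5-yl}ethyl 3-methylbutanoate
Conditions: pyridine, DMAP (cat.), CH2Cl2, 0 °C → rt
Reagents that add atoms: 3-methylbutanoyl chloride (13), CC(C)CC(Cl)=O
Why: DMAP-catalysed acylation of both secondary alcohols by the acid chloride in a pyridine-buffered medium, which avoids ionisation at the benzylic carbons; no stereocentre is touched.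

Step 10
Reactants: 14 (1R)-1-{(2R,3R)-3-[(3-methylbutanoyl)oxy]-2-[1-(4,4,5,5-tetramethyl-1,3,2-dioxaborolan-2-yl)ethenyl]-2,3-dihydro-1-benzofuran-5-yl}ethyl 3-methylbutanoate
Product: 16 (1R)-1-{(2R,3R)-2-(3-hydroxyprop-1-en-2-yl)-3-[(3-methylbutanoyl)oxy]-2,3-dihydro-1-benzofuran-5-yl}ethyl 3-methylbutanoate, via allylic pinacol boronate 15 (not isolated)
Conditions: ICH2Cl, i-PrMgCl·LiCl, THF, −78 °C → rt; then NaBO3·4H2O, THF/H2O, 0 °C → rt
Reagents that add atoms: chloroiodomethane, ClCI; sodium perborate (NaBO3, used as the tetrahydrate), [Na+].[O-]OB=O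
Why: Matteson homologation: the carbenoid ClCH2MgCl, made by iodine–magnesium exchange, adds to boron and the alkenyl group migrates with loss of chloride to give the allylic boronate 15, which perborate oxidises to the primary allylic alcohol with the C–O bond where the C–B bond was. The magnesium carbenoid at −78 °C is chosen over the lithium one because it adds to ester carbonyls far more slowly; C2 and C3 are not involved.

Step 11
Reactants: 16 (1R)-1-{(2R,3R)-2-(3-hydroxyprop-1-en-2-yl)-3-[(3-methylbutanoyl)oxy]-2,3-dihydro-1-benzofuran-5-yl}ethyl 3-methylbutanoate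
Product: 17 (1R)-1-{(2R,3R)-3-[(3-methylbutanoyl)oxy]-2-(3-oxoprop-1-en-2-yl)-2,3-dihydro-1-benzofuran-5-yl}ethyl 3-methylbutanoate
Conditions: MnO2, CH2Cl2, rt
Reagents that add atoms: none
Why: MnO2 oxidation of a primary allylic alcohol to the enal under neutral heterogeneous conditions, which avoids both the base that would eliminate the C3 ester toward the benzofuran and the acid that would ionise the benzylic esters.

## Compound list

1 | 5-acetyl-2-hydroxybenzaldehyde | CC(=O)c1ccc(O)c(C=O)c1 | starting material
2 | 3-bromoprop-1-yne | C#CCBr | starting material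
3 | 5-acetyl-2-(prop-2-yn-1-yloxy)benzaldehyde | C#CCOc1ccc(C(C)=O)cc1C=O | intermediate
4 | (1RS)-1-[3-(hydroxymethyl)-4-(prop-2-yn-1-yloxy)phenyl]ethan-1-ol (racemic) | C#CCOc1ccc(C(C)O)cc1CO | intermediate
5 | (1RS)-1-[3-({[tert-butyl(dimethyl)silyl]oxy}methyl)-4-(prop-2-yn-1-yloxy)phenyl]ethyl tert-butyl(dimethyl)silyl ether (racemic) | C#CCOc1ccc(C(C)O[Si](C)(C)C(C)(C)C)cc1CO[Si](C)(C)C(C)(C)C | intermediate
6 | (1RS)-1-[3-({[tert-butyl(dimethyl)silyl]oxy}methyl)-4-(propa-1,2-dien-1-yloxy)phenyl]ethyl tert-butyl(dimethyl)silyl ether (racemic) | C=C=COc1ccc(C(C)O[Si](C)(C)C(C)(C)C)cc1CO[Si](C)(C)C(C)(C)C | intermediate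
7 | (1RS)-1-[3-(hydroxymethyl)-4-(propa-1,2-dien-1-yloxy)phenyl]ethan-1-ol (racemic) | C=C=COc1ccc(C(C)O)cc1CO | intermediate
8 | 5-acetyl-2-(propa-1,2-dien-1-yloxy)benzaldehyde | C=C=COc1ccc(C(C)=O)cc1C=O | intermediate
9 | bis(pinacolato)diboron | CC1(C)OB(OC1(C)C)B1OC(C)(C)C(C)(C)O1 | starting material
10 | 1-{(2R,3R)-3-[(4,4,5,5-tetramethyl-1,3,2-dioxaborolan-2-yl)oxy]-2-[1-(4,4,5,5-tetramethyl-1,3,2-dioxaborolan-2-yl)ethenyl]-2,3-dihydro-1-benzofuran-5-yl}ethan-1-one | C=C(B1OC(C)(C)C(C)(C)O1)[C@H]1Oc2ccc(C(C)=O)cc2[C@H]1OB1OC(C)(C)C(C)(C)O1 | intermediate (not isolated)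
11 | 1-{(2R,3R)-3-hydroxy-2-[1-(4,4,5,5-tetramethyl-1,3,2-dioxaborolan-2-yl)ethenyl]-2,3-dihydro-1-benzofuran-5-yl}ethan-1-one | C=C(B1OC(C)(C)C(C)(C)O1)[C@H]1Oc2ccc(C(C)=O)cc2[C@H]1O | intermediate
12 | (2R,3R)-5-[(1R)-1-hydroxyethyl]-2-[1-(4,4,5,5-tetramethyl-1,3,2-dioxaborolan-2-yl)ethenyl]-2,3-dihydro-1-benzofuran-3-ol | C=C(B1OC(C)(C)C(C)(C)O1)[C@H]1Oc2ccc([C@@H](C)O)cc2[C@H]1O | intermediate
13 | 3-methylbutanoyl chloride | CC(C)CC(Cl)=O | starting material
14 | (1R)-1-{(2R,3R)-3-[(3-methylbutanoyl)oxy]-2-[1-(4,4,5,5-tetramethyl-1,3,2-dioxaborolan-2-yl)ethenyl]-2,3-dihydro-1-benzofuran-5-yl}ethyl 3-methylbutanoate | C=C(B1OC(C)(C)C(C)(C)O1)[C@H]1Oc2ccc([C@@H](C)OC(=O)CC(C)C)cc2[C@H]1OC(=O)CC(C)C | intermediate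
15 | (1R)-1-{(2R,3R)-3-[(3-methylbutanoyl)oxy]-2-[3-(4,4,5,5-tetramethyl-1,3,2-dioxaborolan-2-yl)prop-1-en-2-yl]-2,3-dihydro-1-benzofuran-5-yl}ethyl 3-methylbutanoate | C=C(CB1OC(C)(C)C(C)(C)O1)[C@H]1Oc2ccc([C@@H](C)OC(=O)CC(C)C)cc2[C@H]1OC(=O)CC(C)C | intermediate (not isolated)
16 | (1R)-1-{(2R,3R)-2-(3-hydroxyprop-1-en-2-yl)-3-[(3-methylbutanoyl)oxy]-2,3-dihydro-1-benzofuran-5-yl}ethyl 3-methylbutanoate | C=C(CO)[C@H]1Oc2ccc([C@@H](C)OC(=O)CC(C)C)cc2[C@H]1OC(=O)CC(C)C | intermediate
17 | (1R)-1-{(2R,3R)-3-[(3-methylbutanoyl)oxy]-2-(3-oxoprop-1-en-2-yl)-2,3-dihydro-1-benzofuran-5-yl}ethyl 3-methylbutanoate (CNP0316116.1) | C=C(C=O)[C@H]1Oc2ccc([C@@H](C)OC(=O)CC(C)C)cc2[C@H]1OC(=O)CC(C)C | target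

## Step count and least certain steps

Total: 11 steps. Longest linear sequence: 11 steps (1 → 17).

**Step 7 (key step, proposed new method).** Three things may go wrong:
- direct 1,2-borylation of the aldehyde or protonation of the allylcopper may overtake ring closure;
- facial selectivity may be poor if the short aryl tether, rather than the ligand, shapes the transition state;
- borylcupration in the opposite sense may be followed by loss of aryloxide.

The fallback uses known chemistry and sets out from 8. Diboration of the terminal double bond of the allene with 9 under Pt(dba)2/PCy3 (toluene, rt to 50 °C), a known reaction of allenes, should give the diboryl enol ether 5-acetyl-2-{[(1Z)-2,3-bis(4,4,5,5-tetramethyl-1,3,2-dioxaborolan-2-yl)prop-1-en-1-yl]oxy}benzaldehyde F1. F1 is a γ-aryloxyallylboronate that carries its own aldehyde. Uncatalysed intramolecular allylboration through the same closed transition state should give the cis boryl ether as a racemate: 10 together with its mirror image 1-{(2S,3S)-3-[(4,4,5,5-tetramethyl-1,3,2-dioxaborolan-2-yl)oxy]-2-[1-(4,4,5,5-tetramethyl-1,3,2-dioxaborolan-2-yl)ethenyl]-2,3-dihydro-1-benzofuran-5-yl}ethan-1-one F2. Aqueous work-up then gives 11 and its mirror image 1-{(2S,3S)-3-hydroxy-2-[1-(4,4,5,5-tetramethyl-1,3,2-dioxaborolan-2-yl)ethenyl]-2,3-dihydro-1-benzofuran-5-yl}ethan-1-one F3, which are separated by preparative chromatography on a chiral stationary phase. The fallback rejoins the route at 11; absolute control is replaced by resolution at the cost of half the material.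

**Step 10.** The carbenoid may add to an ester carbonyl, the hindered α-branched alkenyl group may migrate sluggishly, or the esters may suffer under perborate. The fallback sets out from 14. Iododeboronation (NaOMe, then I2, THF/MeOH, −78 °C) should give (1R)-1-{(2S,3R)-2-(1-iodoethenyl)-3-[(3-methylbutanoyl)oxy]-2,3-dihydro-1-benzofuran-5-yl}ethyl 3-methylbutanoate F4; the geometry is unchanged and the C2 descriptor changes only because iodine raises the priority of Ca. Stille coupling of F4 with (tributylstannyl)methanol (Pd(PPh3)4, dioxane, 80 °C) should give 16 directly, where the fallback rejoins the route.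

**Step 8.** The electron-rich para-alkoxy aryl ketone may be reduced slowly and incompletely, and the formic acid medium may cause protodeboronation or acid-promoted dehydration of the benzylic C3 alcohol toward the benzofuran. The fallback sets out from 11:
- Acylation of the C3 hydroxyl with 13 (pyridine, DMAP) gives (2R,3R)-5-acetyl-2-[1-(4,4,5,5-tetramethyl-1,3,2-dioxaborolan-2-yl)ethenyl]-2,3-dihydro-1-benzofuran-3-yl 3-methylbutanoate F5.
- NaBH4 in MeOH reduces the ketone without selectivity to (2R,3R)-5-[(1R)-1-hydroxyethyl]-2-[1-(4,4,5,5-tetramethyl-1,3,2-dioxaborolan-2-yl)ethenyl]-2,3-dihydro-1-benzofuran-3-yl 3-methylbutanoate F6 and its epimer (2R,3R)-5-[(1S)-1-hydroxyethyl]-2-[1-(4,4,5,5-tetramethyl-1,3,2-dioxaborolan-2-yl)ethenyl]-2,3-dihydro-1-benzofuran-3-yl 3-methylbutanoate F7.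
- Immobilised Candida antarctica lipase B with vinyl 3-methylbutanoate, which acylates 1-arylethanols with the usual (R) preference, converts only F6 into 14, where the fallback rejoins the route.
- Recovered F7 is returned to F5 with MnO2 and recycled.

**Step 5.** The liberated ortho benzylic alkoxide may add to the allenyl ether (closure to a cyclic acetal), or the enol-ether-type allene may hydrolyse during work-up or chromatography. The fallback sets out from 3 and masks the carbonyls at their own oxidation level:
- Ethylene glycol and p-TsOH in toluene with removal of water give 2-[5-(2-methyl-1,3-dioxolan-2-yl)-2-(prop-2-yn-1-yloxy)phenyl]-1,3-dioxolane F8.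
- KOt-Bu in THF isomerises it to 2-[5-(2-methyl-1,3-dioxolan-2-yl)-2-(propa-1,2-dien-1-yloxy)phenyl]-1,3-dioxolane F9.
- PPTS in wet acetone at rt removes both acetals to give 8, where the fallback rejoins the route. This relies on the low basicity of an allenyl ether on an electron-poor arene.

This fallback bypasses 4–7 and is two steps shorter, but its last step has the weaker precedent, which is why it is not the main route.

## Further compounds

F1 | step 7 | 5-acetyl-2-{[(1Z)-2,3-bis(4,4,5,5-tetramethyl-1,3,2-dioxaborolan-2-yl)prop-1-en-1-yl]oxy}benzaldehyde | CC(=O)c1ccc(O/C=C(/B2OC(C)(C)C(C)(C)O2)CB2OC(C)(C)C(C)(C)O2)c(C=O)c1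
F2 | step 7 | 1-{(2S,3S)-3-[(4,4,5,5-tetramethyl-1,3,2-dioxaborolan-2-yl)oxy]-2-[1-(4,4,5,5-tetramethyl-1,3,2-dioxaborolan-2-yl)ethenyl]-2,3-dihydro-1-benzofuran-5-yl}ethan-1-one | C=C(B1OC(C)(C)C(C)(C)O1)[C@@H]1Oc2ccc(C(C)=O)cc2[C@@H]1OB1OC(C)(C)C(C)(C)O1
F3 | step 7 | 1-{(2S,3S)-3-hydroxy-2-[1-(4,4,5,5-tetramethyl-1,3,2-dioxaborolan-2-yl)ethenyl]-2,3-dihydro-1-benzofuran-5-yl}ethan-1-one | C=C(B1OC(C)(C)C(C)(C)O1)[C@@H]1Oc2ccc(C(C)=O)cc2[C@@H]1O
F4 | step 10 | (1R)-1-{(2S,3R)-2-(1-iodoethenyl)-3-[(3-methylbutanoyl)oxy]-2,3-dihydro-1-benzofuran-5-yl}ethyl 3-methylbutanoate | C=C(I)[C@H]1Oc2ccc([C@@H](C)OC(=O)CC(C)C)cc2[C@H]1OC(=O)CC(C)C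
F5 | step 8 | (2R,3R)-5-acetyl-2-[1-(4,4,5,5-tetramethyl-1,3,2-dioxaborolan-2-yl)ethenyl]-2,3-dihydro-1-benzofuran-3-yl 3-methylbutanoate | C=C(B1OC(C)(C)C(C)(C)O1)[C@H]1Oc2ccc(C(C)=O)cc2[C@H]1OC(=O)CC(C)C
F6 | step 8 | (2R,3R)-5-[(1R)-1-hydroxyethyl]-2-[1-(4,4,5,5-tetramethyl-1,3,2-dioxaborolan-2-yl)ethenyl]-2,3-dihydro-1-benzofuran-3-yl 3-methylbutanoate | C=C(B1OC(C)(C)C(C)(C)O1)[C@H]1Oc2ccc([C@@H](C)O)cc2[C@H]1OC(=O)CC(C)C
F7 | step 8 | (2R,3R)-5-[(1S)-1-hydroxyethyl]-2-[1-(4,4,5,5-tetramethyl-1,3,2-dioxaborolan-2-yl)ethenyl]-2,3-dihydro-1-benzofuran-3-yl 3-methylbutanoate | C=C(B1OC(C)(C)C(C)(C)O1)[C@H]1Oc2ccc([C@H](C)O)cc2[C@H]1OC(=O)CC(C)C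
F8 | step 5 | 2-[5-(2-methyl-1,3-dioxolan-2-yl)-2-(prop-2-yn-1-yloxy)phenyl]-1,3-dioxolane | C#CCOc1ccc(C2(C)OCCO2)cc1C1OCCO1
F9 | step 5 | 2-[5-(2-methyl-1,3-dioxolan-2-yl)-2-(propa-1,2-dien-1-yloxy)phenyl]-1,3-dioxolane | C=C=COc1ccc(C2(C)OCCO2)cc1C1OCCO1
A1 | alternative 1 | (1R)-1-[(2R,3R)-3-(3-methylbutanoyloxy)-2-(prop-1-en-2-yl)-2,3-dihydro-1-benzofuran-5-yl]ethyl 3-methylbutanoate | C=C(C)[C@H]1Oc2ccc([C@@H](C)OC(=O)CC(C)C)cc2[C@H]1OC(=O)CC(C)C
A2 | alternative 1 | (3R,4R)-4-(ethynyloxy)-5-methylhex-5-en-1-yn-3-yl 3-methylbutanoate | C=C(C)[C@@H](OC#C)[C@@H](C#C)OC(=O)CC(C)C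
A3 | alternative 1 | (2R)-but-3-yn-2-yl 3-methylbutanoate | C#C[C@@H](C)OC(=O)CC(C)C
A4 | alternative 2 | (3aR,8bR)-7-acetyl-3a,8b-dihydrofuro[3,2-b][1]benzofuran-2(3H)-one | O=C1C[C@H]2Oc3ccc(C(C)=O)cc3[C@H]2O1
A5 | alternative 2 | [(2S)-5-acetyl-2,3-dihydro-1-benzofuran-2-yl]acetic acid | OC(=O)C[C@H]1Oc2ccc(C(C)=O)cc2C1
A6 | alternative 3 | (3aR,8bR)-7-acetyl-3-methylidene-3a,8b-dihydrofuro[3,2-b][1]benzofuran-2(3H)-one | C=C1[C@H]2Oc3ccc(C(C)=O)cc3[C@H]2OC1=O
A7 | alternative 3 | 1-{4-hydroxy-3-[(1S)-1-hydroxybuta-2,3-dien-1-yl]phenyl}ethan-1-one | C=C=C[C@H](O)c1cc(C(C)=O)ccc1O
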